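**Plan**

- Retrosynthesis: the aryl silyl ether is cut last, then the C8–vinyl bond of the stilbene (cross-coupling), giving an (S)-8-iodo-5,7-dimethoxyflavan and a ring-A (E)-styrylboronate. The flavan is then cut at O1–C2 and C3–C4.
- Enabling feature: the pyran ring O1–C2–C3–C4, fused at C4a/C8a to the 5,7-dimethoxy arene, consists of a phenol oxygen, one benzylic CH2 and the two carbons of styrene. It is therefore an o-quinone methide (from a 2-hydroxybenzyl alcohol) plus styrene.
- Forward order: the iodinated salicyl alcohol and styrene close the pyran ring (the only ring formed). The ring-A vinylboronate, made in four steps from 2,6-dimethoxytoluene, is then joined at C8, and the phenol is unmasked.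
- Stereochemistry: C2 is the only stereocentre and is set as S in the cycloaddition by a chiral Brønsted acid. The E alkene comes from a boron-Wittig olefination and a geometry-retaining Suzuki coupling.
- The stilbene arm is attached after the acid step so that no electron-rich alkene or extra nucleophilic arene competes for the quinone methide. Iodine at C8 serves as coupling handle and as deactivating group.

Key step: step 3

Assumption: the sense of induction of the chiral acid cannot be predicted for this quinone methide; the catalyst enantiomer meant is the one that delivers the 2S series, as judged from the first run (the iodine of the cycloadduct allows assignment by anomalous X-ray dispersion).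

**Route**

Step 1
Reactants: 1 2-hydroxy-4,6-dimethoxybenzaldehyde
Product: 2 2-hydroxy-3-iodo-4,6-dimethoxybenzaldehyde
Conditions: BnMe3N[ICl2] (1.05 equiv), NaHCO3, CH2Cl2–MeOH, rt
Reagents that add atoms: benzyltrimethylammonium dichloroiodate, C[N+](C)(C)Cc1ccccc1.Cl[I-]Cl
Why: Electrophilic aromatic iodination in which the chelated 2-hydroxyl directs the iodonium equivalent to its free ortho carbon C3, the less crowded of the two activated sites and the one attacked in the analogous 2-hydroxy-4,6-dimethoxyacetophenone, while stoichiometric reagent and bicarbonate buffer should stop the reaction at the mono-iodide (regiochemistry to be confirmed by NOE from the remaining aryl H to both methoxy groups).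

Step 2
Reactants: 2 2-hydroxy-3-iodo-4,6-dimethoxybenzaldehyde
Product: 3 2-(hydroxymethyl)-6-iodo-3,5-dimethoxyphenol
Conditions: NaBH4, THF–MeOH, 0 °C; pH 7 buffer work-up, used promptly
Reagents that add atoms: none
Why: Sodium borohydride reduction of an aryl aldehyde to the primary benzylic alcohol leaves the aryl iodide alone, and low temperature with a neutral work-up should keep the easily ionised 2-hydroxybenzyl alcohol from losing water.

Step 3
Reactants: 3 2-(hydroxymethyl)-6-iodo-3,5-dimethoxyphenol; 4 styrene
Product: 6 (2S)-8-iodo-5,7-dimethoxy-2-phenylchromane, via o-quinone methide 5 (not isolated)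
Conditions: 3,3'-bis(2,4,6-triisopropylphenyl)-1,1'-binaphthyl-2,2'-diyl N-triflylphosphoramide (10 mol %, using the enantiomer that gives the 2S flavan), styrene (20 equiv), toluene, 5 Å molecular sieves, −30 °C, 3 added slowly over several hours
Reagents that add atoms: none
Why: Proposed new method: the chiral acid protonates the benzylic hydroxyl of 3, water leaves with the help of the two methoxy groups and the phenol, and o-quinone methide 5 (exocyclic CH2 = future C4, carbonyl carbon = future C8a) remains hydrogen-bonded and ion-paired to the chiral phosphoramide anion; styrene then adds in an asynchronous inverse-electron-demand hetero-Diels–Alder reaction in which its CH2 terminus bonds to the methide carbon (C3–C4) and the emerging benzylic cation is captured by the quinone methide oxygen (O1–C2). The closest known reaction type is the chiral phosphoric acid or N-triflylphosphoramide catalysed [4+2] cycloaddition of in situ o-quinone methides that carry an aryl group on the methide carbon with activated styrenes, together with the uncatalysed thermal o-quinone methide–styrene route to racemic flavans; enantiocontrol for an unsubstituted methide and plain styrene, where C2 is the only stereocentre, is the untested part. The pyran ring closes by intermolecular [4+2] cycloaddition, four atoms (O1, C8a, C4a, C4) coming from 5 and two (C2, C3) from styrene. C2 is set by the catalyst alone: the confined anion bound at the O1 end blocks one face of the heterodiene and places the phenyl group of the incoming styrene in its pocket, so that one enantiotopic face of the alkene is bonded, and the plain 1-phenylalkyl aryl ether formed should not re-ionise under the catalyst. The step needs regioselectivity, which the polarisation of styrene secures (phenyl ends up at C2 because the benzylic carbon carries the positive charge), and chemoselectivity for styrene over Friedel–Crafts attack by the free C6–H of a second molecule, which is secured by the deactivating iodine at C8, by the absence of any other alkene or electron-rich arene at this stage, by a large excess of styrene and by slow addition of 3.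

Step 4
Reactants: 7 2,6-dimethoxytoluene
Product: 9 3,5-dimethoxy-4-methylphenol, via aryl pinacolboronate 8 (not isolated)
Conditions: [Ir(OMe)(cod)]2 (1 mol %), 4,4'-di-tert-butyl-2,2'-bipyridine, B2pin2 (0.7 equiv), THF, 80 °C; then 30% H2O2, aq NaOH, 0 °C to rt
Reagents that add atoms: bis(pinacolato)diboron, CC1(C)OB(B2OC(C)(C)C(C)(C)O2)OC1(C)C (boryl group of 8); hydrogen peroxide, OO (phenol oxygen of 9)
Why: Iridium-catalysed aromatic C–H borylation is governed by sterics and should take the only ring C–H without an ortho substituent (C4, para to the methyl group), and the aryl boronate is oxidised in the same flask by basic peroxide to the phenol at that carbon.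

Step 5
Reactants: 9 3,5-dimethoxy-4-methylphenol
Product: 10 6-hydroxy-2,4-dimethoxy-3-methylbenzaldehyde
Conditions: MgCl2, Et3N, (CH2O)n, MeCN, reflux; aq HCl work-up
Reagents that add atoms: paraformaldehyde (as formaldehyde), C=O
Why: Magnesium-mediated ortho-formylation of a phenol (Casnati–Skattebøl reaction), in which the magnesium phenoxide delivers formaldehyde to an ortho carbon and a second formaldehyde oxidises the benzylic alkoxide; the two ortho positions of 9 are equivalent and the para position is blocked by methyl, so a single aldehyde should result.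

Step 6
Reactants: 10 6-hydroxy-2,4-dimethoxy-3-methylbenzaldehyde
Product: 11 2,4-dimethoxy-3-methyl-6-(triisopropylsilyloxy)benzaldehyde
Conditions: TIPSCl, imidazole, DMF, rt
Reagents that add atoms: chlorotriisopropylsilane, CC(C)[Si](Cl)(C(C)C)C(C)C
Why: Silylation of a phenol with a trialkylsilyl chloride and imidazole; the triisopropylsilyl ether is chosen because it should survive the lithium amide of step 7 and the aqueous phosphate of step 8 and still leave with fluoride.

Step 7
Reactants: 11 2,4-dimethoxy-3-methyl-6-(triisopropylsilyloxy)benzaldehyde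
Product: 12 (E)-2-{2-[2,4-dimethoxy-3-methyl-6-(triisopropylsilyloxy)phenyl]ethenyl}-4,4,5,5-tetramethyl-1,3,2-dioxaborolane
Conditions: CH2(Bpin)2, LiTMP (lithium 2,2,6,6-tetramethylpiperidide, commercial solution), THF, 0 °C; then 11, −78 °C to rt
Reagents that add atoms: bis(4,4,5,5-tetramethyl-1,3,2-dioxaborolan-2-yl)methane, CC1(C)OB(CB2OC(C)(C)C(C)(C)O2)OC1(C)C
Why: Boron-Wittig olefination, in which lithiated bis(pinacolboryl)methane adds to the aldehyde and the β-alkoxy boronate undergoes syn B–O elimination, which for aryl aldehydes gives the (E)-alkenyl boronate.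

Step 8
Reactants: 6 (2S)-8-iodo-5,7-dimethoxy-2-phenylchromane; 12 (E)-2-{2-[2,4-dimethoxy-3-methyl-6-(triisopropylsilyloxy)phenyl]ethenyl}-4,4,5,5-tetramethyl-1,3,2-dioxaborolane
Product: 13 {2-[(E)-2-((2S)-5,7-dimethoxy-2-phenylchroman-8-yl)ethenyl]-3,5-dimethoxy-4-methylphenoxy}triisopropylsilane
Conditions: Pd(OAc)2 (5 mol %), SPhos (10 mol %), K3PO4, toluene–H2O, 80 °C
Reagents that add atoms: none
Why: Suzuki–Miyaura cross-coupling of an aryl iodide with an alkenyl pinacolboronate proceeds with retention of the E geometry; the electron-rich biaryl phosphine is chosen for oxidative addition at the doubly ortho-substituted, electron-rich C8–I bond, and the C2 benzylic ether has no site that base can epimerise.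

Step 9
Reactants: 13 {2-[(E)-2-((2S)-5,7-dimethoxy-2-phenylchroman-8-yl)ethenyl]-3,5-dimethoxy-4-methylphenoxy}triisopropylsilane
Product: 14 2-{(E)-2-[(2S)-5,7-dimethoxy-2-phenyl-3,4-dihydro-2H-chromen-8-yl]ethenyl}-3,5-dimethoxy-4-methylphenol (CNP0000264.1)
Conditions: Bu4NF, AcOH, THF, 0 °C
Reagents that add atoms: none
Why: Fluoride cleavage of an aryl silyl ether, buffered with acetic acid so that the phenoxide is protonated at once; the stilbene and the C2 benzylic ether are inert to fluoride.

**Compound list**

1 | 2-hydroxy-4,6-dimethoxybenzaldehyde | COc1cc(OC)c(C=O)c(O)c1 | starting material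
2 | 2-hydroxy-3-iodo-4,6-dimethoxybenzaldehyde | COc1cc(OC)c(C=O)c(O)c1I | intermediate
3 | 2-(hydroxymethyl)-6-iodo-3,5-dimethoxyphenol | OCc1c(OC)cc(OC)c(I)c1O | intermediate
4 | styrene | C=Cc1ccccc1 | starting material
5 | 2-iodo-3,5-dimethoxy-6-methylidenecyclohexa-2,4-dien-1-one (o-quinone methide) | C=C1C(OC)=CC(OC)=C(I)C1=O | intermediate (not isolated)
6 | (2S)-8-iodo-5,7-dimethoxy-2-phenylchromane | COc1cc(OC)c2c(c1I)O[C@H](c1ccccc1)CC2 | intermediate
7 | 2,6-dimethoxytoluene | COc1cccc(OC)c1C | starting material
8 | 2-(3,5-dimethoxy-4-methylphenyl)-4,4,5,5-tetramethyl-1,3,2-dioxaborolane | COc1cc(B2OC(C)(C)C(C)(C)O2)cc(OC)c1C | intermediate (not isolated)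
9 | 3,5-dimethoxy-4-methylphenol | COc1cc(O)cc(OC)c1C | intermediate
10 | 6-hydroxy-2,4-dimethoxy-3-methylbenzaldehyde | COc1cc(O)c(C=O)c(OC)c1C | intermediate
11 | 2,4-dimethoxy-3-methyl-6-(triisopropylsilyloxy)benzaldehyde | COc1cc(O[Si](C(C)C)(C(C)C)C(C)C)c(C=O)c(OC)c1C | intermediate
12 | (E)-2-{2-[2,4-dimethoxy-3-methyl-6-(triisopropylsilyloxy)phenyl]ethenyl}-4,4,5,5-tetramethyl-1,3,2-dioxaborolane | COc1cc(O[Si](C(C)C)(C(C)C)C(C)C)c(/C=C/B2OC(C)(C)C(C)(C)O2)c(OC)c1C | intermediate
13 | {2-[(E)-2-((2S)-5,7-dimethoxy-2-phenylchroman-8-yl)ethenyl]-3,5-dimethoxy-4-methylphenoxy}triisopropylsilane | COc1cc(O[Si](C(C)C)(C(C)C)C(C)C)c(/C=C/c2c(OC)cc(OC)c3c2O[C@H](c2ccccc2)CC3)c(OC)c1C | intermediate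
14 | 2-{(E)-2-[(2S)-5,7-dimethoxy-2-phenyl-3,4-dihydro-2H-chromen-8-yl]ethenyl}-3,5-dimethoxy-4-methylphenol | COc1cc(O)c(/C=C/c2c(OC)cc(OC)c3c2O[C@H](c2ccccc2)CC3)c(OC)c1C | target

**Step count**

Total: 9 steps. Longest linear sequence: 6 steps (7 → 9 → 10 → 11 → 12 → 13 → 14, steps 4–9); the flavan branch (steps 1–3) joins at step 8.

**Steps most likely to fail**

1. Step 3 (proposed method). What may go wrong: weak facial discrimination at a methide carbon that carries no substituent, or consumption of the quinone methide by Friedel–Crafts self-alkylation before styrene adds. The fallback uses known chemistry, sets out from 2 and returns at 6.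
 - Aldol condensation of 2 with acetophenone (KOH, EtOH) should give the chalcone (E)-3-(2-hydroxy-3-iodo-4,6-dimethoxyphenyl)-1-phenylprop-2-en-1-one F1.
 - Copper hydride conjugate reduction ([(Ph3P)CuH]6 cat., PhSiH3) should give the saturated ketone 3-(2-hydroxy-3-iodo-4,6-dimethoxyphenyl)-1-phenylpropan-1-one F2.
 - Noyori transfer hydrogenation with RuCl[(R,R)-TsDPEN](p-cymene) and HCO2H–Et3N should give the carbinol 2-[(3R)-3-hydroxy-3-phenylpropyl]-6-iodo-3,5-dimethoxyphenol F3.
 - Intramolecular Mitsunobu etherification (PPh3, DIAD, THF) closes the pyran ring by SN2 displacement with inversion, delivering 6 in the 2S series.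

2. Step 7. What may go wrong: sluggish addition of the bulky α-boryl carbanion to the crowded, donor-deactivated aldehyde, or oxygen-to-oxygen silyl migration at the alkoxide stage. The fallback sets out from 11 and returns at 12.
 - Corey–Fuchs olefination (CBr4, PPh3, CH2Cl2) should give the dibromoalkene [2-(2,2-dibromoethenyl)-3,5-dimethoxy-4-methylphenoxy]triisopropylsilane F4.
 - n-BuLi (2 equiv, THF, −78 °C) converts it into the alkyne (2-ethynyl-3,5-dimethoxy-4-methylphenoxy)triisopropylsilane F5.
 - Cp2ZrHCl-catalysed syn hydroboration with pinacolborane gives 12 as the E isomer only.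

3. Step 8. What may go wrong: slow transmetalation of the alkenylboronate at the congested arylpalladium intermediate, with protodeboronation or homocoupling of 12 taking over. The fallback sets out from 11 and 6 and returns at 13.
 - Wittig methylenation of 11 (Ph3PCH3Br, KOt-Bu, THF) gives the styrene (2-ethenyl-3,5-dimethoxy-4-methylphenoxy)triisopropylsilane F6.
 - Mizoroki–Heck coupling of F6 with 6 under Jeffery conditions (Pd(OAc)2, Bu4NCl, NaHCO3, DMF, 80 °C) arylates the terminal carbon and should give the E stilbene 13 without any boron reagent.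

Further compounds
F1 | step 3 | (E)-3-(2-hydroxy-3-iodo-4,6-dimethoxyphenyl)-1-phenylprop-2-en-1-one | O=C(/C=C/c1c(OC)cc(OC)c(I)c1O)c1ccccc1
F2 | step 3 | 3-(2-hydroxy-3-iodo-4,6-dimethoxyphenyl)-1-phenylpropan-1-one | O=C(CCc1c(OC)cc(OC)c(I)c1O)c1ccccc1
F3 | step 3 | 2-[(3R)-3-hydroxy-3-phenylpropyl]-6-iodo-3,5-dimethoxyphenol | O[C@@H](c1ccccc1)CCc1c(OC)cc(OC)c(I)c1O
F4 | step 7 | [2-(2,2-dibromoethenyl)-3,5-dimethoxy-4-methylphenoxy]triisopropylsilane | COc1cc(O[Si](C(C)C)(C(C)C)C(C)C)c(C=C(Br)Br)c(OC)c1C
F5 | step 7 | (2-ethynyl-3,5-dimethoxy-4-methylphenoxy)triisopropylsilane | COc1cc(O[Si](C(C)C)(C(C)C)C(C)C)c(C#C)c(OC)c1C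
F6 | step 8 | (2-ethenyl-3,5-dimethoxy-4-methylphenoxy)triisopropylsilane | COc1cc(O[Si](C(C)C)(C(C)C)C(C)C)c(C=C)c(OC)c1C
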